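## Retrosynthetic overview

- The quinone is unveiled last by oxidative demethylation of a 2,5-dimethoxy-3-methylphenyl precursor.
- The single stereocenter (C5 of the lactone, S) is set by a chiral Brønsted-acid-catalysed protonation at C5 of a 3,5-dialkyl-2-silyloxyfuran.
- The C5–CH2 bond comes from SN2 alkylation of a C5-lithiated 3-homoprenyl-2-silyloxyfuran with an E,E-allylic bromide.
- The allylic bromide comes from an aryl Grignard plus geranyl bromide, then SeO2 allylic oxidation and Appel bromination. The butenolide comes from 3-bromofuran-2(5H)-one by Negishi coupling.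
- Ring order: no ring is constructed. The lactone ring is bought, aromatised to the furan, then returned to the butenolide in the asymmetric step; the benzoquinone ring is unmasked from the bought arene at the end.

Assumption: the bromoarene and the bromobutenolide starting materials are bought. The facial sense of the new protonation cannot be predicted with certainty, so whichever acid antipode delivers the S lactone is taken.

## Route

Step 1
Reactants: 1 1-bromo-2,5-dimethoxy-3-methylbenzene; 2 geranyl bromide
Product: 4 1-[(2E)-3,7-dimethylocta-2,6-dien-1-yl]-2,5-dimethoxy-3-methylbenzene, via (2,5-dimethoxy-3-methylphenyl)magnesium bromide 3 (not isolated)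
Conditions: Mg, THF, 50 °C; then CuI (5 mol %), 2, THF, −20 to 0 °C
Reagents that add atoms: none
Why: Copper-catalysed Grignard allylic substitution goes SN2 at the primary carbon of geranyl bromide (its γ-carbon is fully substituted), so the E double bond is kept and no stereocenter is formed.

Step 2
Reactants: 4 1-[(2E)-3,7-dimethylocta-2,6-dien-1-yl]-2,5-dimethoxy-3-methylbenzene
Product: 5 (2E,6E)-8-(2,5-dimethoxy-3-methylphenyl)-2,6-dimethylocta-2,6-dien-1-ol
Conditions: SeO2 (0.3 equiv), t-BuOOH (3 equiv), salicylic acid (10 mol %), CH2Cl2, rt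
Reagents that add atoms: SeO2 (O=[Se]=O), which delivers the oxygen; tert-butyl hydroperoxide (CC(C)(C)OO), which restores it
Why: Riley allylic oxidation (ene reaction then [2,3]-shift) attacks the E-methyl group of the terminal trisubstituted double bond preferentially, giving the E-allylic alcohol without a stereocenter.

Step 3
Reactants: 5 (2E,6E)-8-(2,5-dimethoxy-3-methylphenyl)-2,6-dimethylocta-2,6-dien-1-ol
Product: 6 1-[(2E,6E)-8-bromo-3,7-dimethylocta-2,6-dien-1-yl]-2,5-dimethoxy-3-methylbenzene
Conditions: CBr4, PPh3, CH2Cl2, 0 °C; used at once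
Reagents that add atoms: carbon tetrabromide (BrC(Br)(Br)Br)
Why: Appel bromination converts the primary allylic alcohol to the bromide under neutral conditions that leave the electron-rich arene and both E double bonds untouched.

Step 4
Reactants: 7 5-bromo-2-methylpent-2-ene; 8 3-bromofuran-2(5H)-one
Product: 11 3-(4-methylpent-3-en-1-yl)furan-2(5H)-one, via (4-methylpent-3-en-1-yl)magnesium bromide 9 (not isolated), via chloro(4-methylpent-3-en-1-yl)zinc 10 (not isolated)
Conditions: Mg, THF, rt; ZnCl2, THF, 0 °C; then 8, Pd(dppf)Cl2 (3 mol %), THF, rt to 40 °C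
Reagents that add atoms: none
Why: Negishi coupling of the primary alkylzinc with the vinylic C–Br bond works because Pd(dppf)Cl2 suppresses β-hydride elimination and the neutral organozinc tolerates the lactone.

Step 5
Reactants: 11 3-(4-methylpent-3-en-1-yl)furan-2(5H)-one
Product: 12 triisopropyl{[3-(4-methylpent-3-en-1-yl)furan-2-yl]oxy}silane
Conditions: TIPSOTf, Et3N, CH2Cl2, 0 °C
Reagents that add atoms: triisopropylsilyl trifluoromethanesulfonate (CC(C)[Si](C(C)C)(C(C)C)OS(=O)(=O)C(F)(F)F)
Why: Soft enolisation and O-silylation of the butenolide gives the aromatic 2-silyloxyfuran, and the bulky silyl group is chosen to survive the next metalation.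

Step 6
Reactants: 12 triisopropyl{[3-(4-methylpent-3-en-1-yl)furan-2-yl]oxy}silane; 6 1-[(2E,6E)-8-bromo-3,7-dimethylocta-2,6-dien-1-yl]-2,5-dimethoxy-3-methylbenzene
Product: 14 ({5-[(2E,6E)-8-(2,5-dimethoxy-3-methylphenyl)-2,6-dimethylocta-2,6-dien-1-yl]-3-(4-methylpent-3-en-1-yl)furan-2-yl}oxy)triisopropylsilane, via C5-lithiated silyloxyfuran 13 (not isolated)
Conditions: s-BuLi, TMEDA, THF, 0 °C; then 6, −78 to −20 °C
Reagents that add atoms: none
Why: α-Metalation of the furan at C5, its only free α-position, then SN2 alkylation of the 2-furyllithium with the primary allylic bromide forms the C5–CH2 bond with both E double bonds intact and still no stereocenter.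

Step 7
Reactants: 14 ({5-[(2E,6E)-8-(2,5-dimethoxy-3-methylphenyl)-2,6-dimethylocta-2,6-dien-1-yl]-3-(4-methylpent-3-en-1-yl)furan-2-yl}oxy)triisopropylsilane
Product: 16 (5S)-5-[(2E,6E)-8-(2,5-dimethoxy-3-methylphenyl)-2,6-dimethylocta-2,6-dien-1-yl]-3-(4-methylpent-3-en-1-yl)furan-2(5H)-one, via O-silyl lactone oxocarbenium ion 15 (not isolated)
Conditions: 3,3'-bis(2,4,6-triisopropylphenyl)-1,1'-binaphthyl-2,2'-diyl N-triflyl thiophosphoramide (5 mol %, enantiomer selected for the 5S product), PhOH (1.1 equiv), toluene, −78 °C; Et3N quench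
Reagents that add atoms: none
Why: Proposed new method: catalytic enantioselective vinylogous protonation of a 2-silyloxyfuran; C5 is the most nucleophilic carbon of the silyloxyfuran (as in vinylogous Mukaiyama reactions), so the strong chiral acid transfers its proton there inside a tight ion pair whose binaphthyl pocket has to expose the Re face of C5, giving the S-configured cation 15, which hands its silyl group to phenol (too weak an acid to protonate 14 itself, so there is no racemic background) and regenerates the catalyst; the closest known reaction type is the chiral N-triflyl thiophosphoramide- or disulfonimide-catalysed enantioselective protonation of silyl enol ethers and silyl ketene acetals with an achiral stoichiometric proton source, which has not been shown at the γ-carbon of a silyloxyfuran.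

Step 8
Reactants: 16 (5S)-5-[(2E,6E)-8-(2,5-dimethoxy-3-methylphenyl)-2,6-dimethylocta-2,6-dien-1-yl]-3-(4-methylpent-3-en-1-yl)furan-2(5H)-one
Product: 17 (5S)-5-[(2E,6E)-2,6-dimethyl-8-(5-methyl-3,6-dioxocyclohexa-1,4-dien-1-yl)octa-2,6-dien-1-yl]-3-(4-methylpent-3-en-1-yl)furan-2(5H)-one
Conditions: (NH4)2Ce(NO3)6 (2.5 equiv), MeCN/H2O 3:1, 0 °C, 15 min
Reagents that add atoms: water (O)
Why: Oxidative demethylation of the para-dimethoxyarene by tetravalent cerium with attack of water gives the para-quinone under cold acidic conditions that neither touch the trisubstituted alkenes nor epimerise C5.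

## Compound list

1 | 1-bromo-2,5-dimethoxy-3-methylbenzene | COc1cc(C)c(OC)c(Br)c1 | starting material
2 | geranyl bromide, (2E)-1-bromo-3,7-dimethylocta-2,6-diene | CC(C)=CCC/C(C)=C/CBr | starting material
3 | (2,5-dimethoxy-3-methylphenyl)magnesium bromide | COc1cc(C)c(OC)c([Mg]Br)c1 | intermediate
4 | 1-[(2E)-3,7-dimethylocta-2,6-dien-1-yl]-2,5-dimethoxy-3-methylbenzene | CC(C)=CCC/C(C)=C/Cc1cc(OC)cc(C)c1OC | intermediate
5 | (2E,6E)-8-(2,5-dimethoxy-3-methylphenyl)-2,6-dimethylocta-2,6-dien-1-ol | OC/C(C)=C/CC/C(C)=C/Cc1cc(OC)cc(C)c1OC | intermediate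
6 | 1-[(2E,6E)-8-bromo-3,7-dimethylocta-2,6-dien-1-yl]-2,5-dimethoxy-3-methylbenzene | BrC/C(C)=C/CC/C(C)=C/Cc1cc(OC)cc(C)c1OC | intermediate
7 | 5-bromo-2-methylpent-2-ene | CC(C)=CCCBr | starting material
8 | 3-bromofuran-2(5H)-one | BrC1=CCOC1=O | starting material
9 | (4-methylpent-3-en-1-yl)magnesium bromide | CC(C)=CCC[Mg]Br | intermediate
10 | chloro(4-methylpent-3-en-1-yl)zinc | CC(C)=CCC[Zn]Cl | intermediate
11 | 3-(4-methylpent-3-en-1-yl)furan-2(5H)-one | CC(C)=CCCC1=CCOC1=O | intermediate
12 | triisopropyl{[3-(4-methylpent-3-en-1-yl)furan-2-yl]oxy}silane | CC(C)=CCCc1ccoc1O[Si](C(C)C)(C(C)C)C(C)C | intermediate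
13 | {4-(4-methylpent-3-en-1-yl)-5-[(triisopropylsilyl)oxy]furan-2-yl}lithium | CC(C)=CCCc1cc([Li])oc1O[Si](C(C)C)(C(C)C)C(C)C | intermediate
14 | ({5-[(2E,6E)-8-(2,5-dimethoxy-3-methylphenyl)-2,6-dimethylocta-2,6-dien-1-yl]-3-(4-methylpent-3-en-1-yl)furan-2-yl}oxy)triisopropylsilane | CC(C)=CCCc1cc(C/C(C)=C/CC/C(C)=C/Cc2cc(OC)cc(C)c2OC)oc1O[Si](C(C)C)(C(C)C)C(C)C | intermediate
15 | (5S)-C5-protonated O-triisopropylsilyl lactone oxocarbenium ion (paired with the catalyst anion) | CC(C)=CCCC1=C[C@H](C/C(C)=C/CC/C(C)=C/Cc2cc(OC)cc(C)c2OC)OC1=[O+][Si](C(C)C)(C(C)C)C(C)C | intermediate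
16 | (5S)-5-[(2E,6E)-8-(2,5-dimethoxy-3-methylphenyl)-2,6-dimethylocta-2,6-dien-1-yl]-3-(4-methylpent-3-en-1-yl)furan-2(5H)-one | CC(C)=CCCC1=C[C@H](C/C(C)=C/CC/C(C)=C/Cc2cc(OC)cc(C)c2OC)OC1=O | intermediate
17 | (5S)-5-[(2E,6E)-2,6-dimethyl-8-(5-methyl-3,6-dioxocyclohexa-1,4-dien-1-yl)octa-2,6-dien-1-yl]-3-(4-methylpent-3-en-1-yl)furan-2(5H)-one | CC(C)=CCCC1=C[C@H](C/C(C)=C/CC/C(C)=C/CC2=CC(=O)C=C(C)C2=O)OC1=O | target

## Step count and risks

Total step count: 8. Longest linear sequence: 6 steps (steps 1, 2, 3, 6, 7, 8, from 1); the butenolide arm adds steps 4 and 5 before the convergence in step 6.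

The three steps most likely to fail:

1. Step 7 (the proposed new protonation). The risks are competing C3 protonation, slow transfer of the bulky silyl group to phenol, and modest facial selectivity with purely aliphatic substituents. The fallback uses known chemistry, sets out from 14 and comes back at 16. The silyl ether of 14 is cleaved with Bu4NF in THF at −78 °C and the dienolate is quenched with AcOH, which protonates kinetically at C3. This gives the deconjugated lactone 5-[(2E,6E)-8-(2,5-dimethoxy-3-methylphenyl)-2,6-dimethylocta-2,6-dien-1-yl]-3-(4-methylpent-3-en-1-yl)furan-2(3H)-one F1, whose racemic C3 centre is erased in the next operation. F1 is then isomerised with a bifunctional 6'-hydroxy cinchona alkaloid (10 mol %, CH2Cl2, −20 °C). This is the known organocatalytic proton-transfer isomerisation of β,γ- to α,β-unsaturated butenolides, which sets C5 by enantioselective γ-protonation. The quinine- or quinidine-derived pseudo-enantiomer that gives S is chosen, and the product is 16.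

2. Step 6 (metalation and alkylation). The furyllithium may deprotonate the doubly activated ArCH2 position of 6 or give Wurtz-type products, and 14 is sensitive to hydrolysis. The fallback sets out from 12 and 6 and comes back at 14. Instead of metalation, 12 and 6 are combined with AgOCOCF3 (1.1 equiv) in CH2Cl2 at −78 °C. Silver-assisted ionisation of the allylic bromide and γ-selective vinylogous alkylation of the silyloxyfuran give the racemic lactone 5-[(2E,6E)-8-(2,5-dimethoxy-3-methylphenyl)-2,6-dimethylocta-2,6-dien-1-yl]-3-(4-methylpent-3-en-1-yl)furan-2(5H)-one F2. TIPSOTf and Et3N in CH2Cl2 at 0 °C then convert F2 into 14, in which C5 is planar again, so the asymmetric step is unaffected.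

3. Step 4 (Negishi coupling at the α-bromobutenolide). Oxidative addition at the α-position is slow, and conjugate addition or reduction of 8 can compete. The fallback sets out from 7 and comes back at 11, and builds the lactone by olefination instead of cross-coupling. Ethyl 2-(diphenoxyphosphoryl)acetate is alkylated with 7 (NaH, NaI cat., DMF, 60 °C) to ethyl 2-(diphenoxyphosphoryl)-6-methylhept-5-enoate F3. Z-selective Horner–Wadsworth–Emmons olefination of F3 with glycolaldehyde (from its dimer; NaH, THF, −20 °C to rt) gives ethyl (2Z)-2-(2-hydroxyethylidene)-6-methylhept-5-enoate F4. Its cis hydroxy ester closes to 11 in the flask or on brief TsOH treatment.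

Further compounds
F1 | step 7 | 5-[(2E,6E)-8-(2,5-dimethoxy-3-methylphenyl)-2,6-dimethylocta-2,6-dien-1-yl]-3-(4-methylpent-3-en-1-yl)furan-2(3H)-one | CC(C)=CCCC1C=C(C/C(C)=C/CC/C(C)=C/Cc2cc(OC)cc(C)c2OC)OC1=O
F2 | step 6 | racemic 5-[(2E,6E)-8-(2,5-dimethoxy-3-methylphenyl)-2,6-dimethylocta-2,6-dien-1-yl]-3-(4-methylpent-3-en-1-yl)furan-2(5H)-one | CC(C)=CCCC1=CC(C/C(C)=C/CC/C(C)=C/Cc2cc(OC)cc(C)c2OC)OC1=O
F3 | step 4 | ethyl 2-(diphenoxyphosphoryl)-6-methylhept-5-enoate | CCOC(=O)C(CCC=C(C)C)P(=O)(Oc1ccccc1)Oc1ccccc1
F4 | step 4 | ethyl (2Z)-2-(2-hydroxyethylidene)-6-methylhept-5-enoate | CCOC(=O)/C(CCC=C(C)C)=C\CO
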